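Abbreviations used throughout: geranyl = (2E)-3,7-dimethylocta-2,6-dien-1-yl; MOM = methoxymethyl.

## The problem

The target 18, (2S)-3′-geranylnaringenin, is a flavanone. Ring A, a phloroglucinol unit with hydroxyls at C5 and C7, is fused through C4a and C8a to the dihydropyranone ring C; ring B hangs from C2 by a single bond and carries a geranyl chain on C3′ next to the C4′ hydroxyl. C2 is the only stereocentre, so nothing in the molecule can relay configuration to it and it must be set by a chiral catalyst or reagent. It is also labile: it is benzylic, bound to O1 and β to the C4 ketone, and base opens ring C to the 2′-hydroxychalcone and recloses it with loss of configuration. C2 is therefore best made late and kept away from base afterwards. The chain holds two trisubstituted olefins, one of fixed E geometry. They exclude hydrogenolysis, electrophilic halogen and strong acid (which would close the C4′ hydroxyl onto the chain), and the C3′–C1″ bond has to be made without allylic transposition. Three phenols must be masked through organolithium, copper, palladium and rhodium chemistry and released without base. The enabling feature is the arrangement around ring C: C4 is an aryl ketone whose neighbour C4a is ortho to the O1-bearing C8a, C3 is a methylene and C2 bears one hydrogen. C3–C4 and C2–H are thus exactly the bonds formed when the formyl C–H of a ring-A benzaldehyde adds across a 1-arylvinyl ether O1–C2(=C3H2)–ring B.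

## Retrosynthesis

**18 from 17 (three O–CH2OCH3 bonds).** The last operation only unmasks the phenols of the tris-MOM flavanone 17. MOM is chosen because it survives butyllithium, copper, palladium and cationic rhodium, directs the first halogen–lithium exchange, and leaves under acid, the only medium in which C2 is configurationally safe. Benzyl ethers would need hydrogenolysis and silyl ethers would migrate to carbon in the ortho-lithiated arene.

**17 from 16 (C3–C4 and C2–H).** Both bonds are cut at once, leading back to the achiral 2-(1-arylvinyloxy)benzaldehyde 16. Two neighbouring cuts were weighed: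
- Cutting O1–C2 (oxa-Michael closure of a 2′-hydroxychalcone) is the reversible process that racemises flavanones and is hard to render selective.
- Cutting C2–C1′ (arylmetal conjugate addition to a chromone) is known and is kept as the fallback, but needs a separately made heterocycle.

The hydroacylation cut is redox-neutral and atom-economical, and forms ring C and the stereocentre together. The forward step needs rhodium to take the terminal carbon C3, one olefin face to be chosen, and decarbonylation to stay slow. All three ring-A oxygens are capped in 16. A free hydroxyl ortho to the formyl group would not help: a rhodium phenoxide chelate holds the metal on the side of the acyl group remote from the enol ether, and a free phenol with a cationic metal releases acid that would hydrolyse the enol ether. The tethered olefin itself provides the chelation that restrains decarbonylation.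

**16 from 15 and 13 (O1–C2).** The aryl–oxygen–vinyl bond is cut between the phenol oxygen of aldehyde 15 and the vinyl carbon of boronate 13. This is the convergent junction of the two aromatic halves, to be made by copper-mediated Chan–Lam coupling under basic, anhydrous conditions that spare the aldehyde and the acid-labile enol ether. Methylenation of the corresponding aryl ester is a neighbouring choice but forces the aldehyde to be masked and unmasked (three more steps); it is held as the fallback. Coupling of the enol triflate 12 with the phenol would need strong base and risks elimination to the arylalkyne.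

**15 from 14 (two O–MOM bonds).** 2,4,6-Trihydroxybenzaldehyde 14 is etherified twice. The third hydroxyl, locked in a hydrogen bond to the formyl oxygen, stays free and is exactly the oxygen that becomes O1.

**13 from 12 from 10 (C–B, then C–O of the triflate).** The 1-arylvinyl boronate 13 comes from the enol triflate 12 by Miyaura borylation, and 12 from the methyl ketone 10, which has only one enolisable position. The two carbons of the acetyl group become C2 and C3 of the target.

**10 from 6 and 7 (C1′–C2).** The acetyl group is attached by acylating the aryllithium from bromide 6 with Weinreb amide 7. Direct ortho-geranylation of 4-hydroxyacetophenone would be shorter, but C-allylation of a para-acyl phenoxide competes poorly with O-alkylation, and a ketone cannot be carried through aryllithium formation.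

**6 from 2 and 3; 2 from 1 (C3′–C1″, O–MOM).** The geranyl chain is attached by copper-mediated substitution of geranyl bromide 3 with the aryl metal from dibromide 2. The MOM oxygen of 2 distinguishes its two bromines, so 2,4-dibromophenol 1 supplies both functional handles of ring B in the right positions.

## Roads not taken

**Alternative 1:** Ring B is built de novo by cutting C2′–C3′ and C4′–C5′. In the forward direction methyl coumalate A2 and the geranyl-substituted siloxyalkyne A3 combine in an inverse-demand [4+2] cycloaddition; loss of CO2 from the bicyclic lactone gives the benzoate A1.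
- Merits: the polarisation of both partners fixes the geranyl group ortho to oxygen, no allylic metal chemistry is involved so transposition cannot occur, and the chain olefins are not touched. The silyl ether of A1 could later be removed by fluoride, which is gentler on the chain than the acid needed for MOM.
- Weak points: A3 is a sensitive ynol ether that needs its own multistep preparation, and the key step constructs a benzene ring that can be bought. A1 must still be converted into a partner for ring C, and the step says nothing about C2.
- Comparison: in certainty of the geranyl position this road is better than step 2 of the chosen plan, which relies on a selective exchange and on substitution at the primary carbon. Against that, the chosen plan reaches bromide 6 in two steps from commercial 1 and 3, and spends its key step on the ring closure and the stereocentre, the real difficulties.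

**Alternative 2:** The chain olefin is built by cutting the bond from C3″ to its methyl group and C1″–C2″. Alkyne A5 undergoes syn methylalumination with AlMe3 and Cp2ZrCl2 (tetravalent zirconium), and the E-alkenylalane A7 is coupled with the benzylic chloride A6 under Pd(PPh3)4 (zerovalent palladium) to give acetal A4.
- Merits: the E geometry follows from the syn addition, the coupling takes place at a benzylic carbon so no allylic isomer can arise, and both operations run in one flask.
- Weak points: the chain is assembled although it is available as 3, and A6 needs several steps of its own. AlMe3 is a strong Lewis acid toward the MOM ether and the dioxolane of A6 and A4. Ring C and C2 are again left open.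
- Comparison: on geometric purity of the olefin this road is at least as good, since commercial 3 can carry some of the Z isomer into 6. The chosen plan answers with a single step from a purchased reagent, and with purification of 3 or of 6 if needed; everything downstream would be the same.

**Alternative 3:** Ring A is built by cutting C4a–C5. Mg(OMe)2 in methanol opens the 4-hydroxy-2-pyrone A9 to the triketo ester A10, whose C4a carbanion attacks the ester carbon in a Claisen condensation to give the acylphloroglucinol A8.
- Merits: ring A arrives with three free, correctly placed hydroxyls and no differentiation problem. The oxygen-bearing benzylic centre is set earlier by dependable asymmetric aldol or reduction chemistry, and ring C would close afterwards by inversion at that centre.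
- Weak points: A10 and A8 are β-silyloxy ketones under alkoxide conditions, so E1cB loss of silanolate threatens the stereocentre. The aldol mode of cyclisation competes with the Claisen mode, and A9 needs a long linear preparation. The later inversion at a benzylic carbon with a para oxygen tends toward ionisation and erosion of enantiopurity.
- Comparison: in reliability of the stereodefining reaction this road is better, because it rests on established asymmetric chemistry while the chosen key step is untested. The chosen plan offers convergence, fewer steps, a stereocentre created last and never exposed to base, and a known fallback that reaches the same intermediate 17.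

Key step: step 8

Assumption: the sense of induction of a chiral bisphosphine on this new substrate class cannot be derived from the carbocyclic models; the enantiomer of the ligand that delivers the (2S) series is fixed in the first experiment, and the route is written for it.

## Route

Step 1
Reactants: 1 2,4-dibromophenol
Product: 2 2,4-dibromo-1-(methoxymethoxy)benzene
Conditions: MOMCl, i-Pr2NEt, CH2Cl2, 0 °C to rt
Reagents that add atoms: chloromethyl methyl ether, COCCl
Why: Williamson-type etherification of a phenol (MOM protection); the acetal oxygen later directs the halogen–lithium exchange to its ortho bromine.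

Step 2
Reactants: 2 2,4-dibromo-1-(methoxymethoxy)benzene; 3 geranyl bromide
Product: 6 4-bromo-2-geranyl-1-(methoxymethoxy)benzene, via aryllithium 4 (not isolated), via arylcopper 5 (not isolated)
Conditions: n-BuLi, Et2O, −78 °C; CuBr·SMe2 (1 equiv), −78 to −40 °C; 3, −78 to 0 °C
Reagents that add atoms: none
Why: Bromine–lithium exchange of 2,4-dibromoaryl ethers takes place at the bromine ortho to the chelating oxygen; the derived arylcopper substitutes geranyl bromide at the primary carbon (SN2 mode) with the E olefin retained, the standard way to attach a geranyl group to an aryl MOM ether.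

Step 3
Reactants: 6 4-bromo-2-geranyl-1-(methoxymethoxy)benzene; 7 N-methoxy-N-methylacetamide
Product: 10 1-[3-geranyl-4-(methoxymethoxy)phenyl]ethan-1-one, via aryllithium 8 (not isolated), via tetrahedral adduct 9 (not isolated)
Conditions: n-BuLi, THF, −78 °C; 7, −78 to 0 °C; aq. NH4Cl
Reagents that add atoms: none
Why: Second bromine–lithium exchange followed by Weinreb ketone synthesis; the chelated adduct 9 cannot add a second aryllithium and collapses to the methyl ketone on work-up.

Step 4
Reactants: 10 1-[3-geranyl-4-(methoxymethoxy)phenyl]ethan-1-one
Product: 12 1-[3-geranyl-4-(methoxymethoxy)phenyl]ethenyl trifluoromethanesulfonate, via potassium enolate 11 (not isolated)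
Conditions: KN(SiMe3)2, THF, −78 °C; PhNTf2, −78 to 0 °C; aq. NH4Cl; Et3N-washed SiO2
Reagents that add atoms: N-phenylbis(trifluoromethanesulfonimide), O=S(=O)(N(c1ccccc1)S(=O)(=O)C(F)(F)F)C(F)(F)F
Why: Enol triflate formation: the ketone has a single enolisable position, and the potassium enolate is sulfonylated on oxygen by the triflimide.

Step 5
Reactants: 12 1-[3-geranyl-4-(methoxymethoxy)phenyl]ethenyl trifluoromethanesulfonate
Product: 13 2-{1-[3-geranyl-4-(methoxymethoxy)phenyl]ethenyl}-4,4,5,5-tetramethyl-1,3,2-dioxaborolane
Conditions: B2pin2, PdCl2(PPh3)2 (3 mol %), PPh3 (6 mol %), KOPh, toluene, 50 °C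
Reagents that add atoms: bis(pinacolato)diboron, CC1(C)OB(OC1(C)C)B1OC(C)(C)C(C)(C)O1
Why: Miyaura borylation of an alkenyl triflate; the weak base KOPh activates the diboron without causing Suzuki homocoupling or elimination of the triflate to the arylalkyne.

Step 6
Reactants: 14 2,4,6-trihydroxybenzaldehyde
Product: 15 2-hydroxy-4,6-bis(methoxymethoxy)benzaldehyde
Conditions: MOMCl (2.1 equiv), i-Pr2NEt, CH2Cl2, 0 °C to rt
Reagents that add atoms: chloromethyl methyl ether, COCCl
Why: Twofold MOM etherification; once the C4 hydroxyl and one ortho hydroxyl are capped, the remaining hydroxyl is held in a hydrogen bond to the formyl oxygen and reacts much more slowly, a pattern well established for 2,4,6-trihydroxyaryl carbonyl compounds.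

Step 7
Reactants: 15 2-hydroxy-4,6-bis(methoxymethoxy)benzaldehyde (2 equiv); 13 2-{1-[3-geranyl-4-(methoxymethoxy)phenyl]ethenyl}-4,4,5,5-tetramethyl-1,3,2-dioxaborolane
Product: 16 2-({1-[3-geranyl-4-(methoxymethoxy)phenyl]ethenyl}oxy)-4,6-bis(methoxymethoxy)benzaldehyde
Conditions: Cu(OAc)2 (2 equiv), pyridine, 4 Å MS, CH2Cl2, dry air, rt; Et3N-washed SiO2
Reagents that add atoms: none
Why: Chan–Lam oxidative C–O coupling of a phenol with an alkenylboron reagent: the 1-arylvinyl group is transferred to divalent copper and reductive elimination from the copper phenoxide forms the O1–C2 bond; the medium is basic and dry, so the aldehyde, the MOM ethers and the new acid-labile enol ether should survive.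

Step 8
Reactants: 16 2-({1-[3-geranyl-4-(methoxymethoxy)phenyl]ethenyl}oxy)-4,6-bis(methoxymethoxy)benzaldehyde
Product: 17 (2S)-2-[3-geranyl-4-(methoxymethoxy)phenyl]-5,7-bis(methoxymethoxy)-2,3-dihydro-4H-chromen-4-one
Conditions: [Rh(cod)2]BF4 (5 mol %), DTBM-SEGPHOS (5.5 mol %; ligand enantiomer chosen for 2S), activated with H2 then purged with Ar, ClCH2CH2Cl, 40 °C
Reagents that add atoms: none
Why: Proposed new method: cationic monovalent rhodium bearing the chiral bisphosphine binds the enol ether olefin and inserts into the formyl C–H bond that points toward it, giving an acyl hydride of trivalent rhodium held in a chelate by the olefin, which is what keeps decarbonylation slow. The hydride migrates to C2 and rhodium takes the terminal carbon C3, giving a seven-membered acyl alkyl rhodacycle, and C–C reductive elimination then joins C3 to C4 and releases the catalyst. Ring C thus closes in a 6-endo mode with respect to the olefin, both olefin carbons ending in the ring. The closest known reaction types are the rhodium–bisphosphine-catalysed enantioselective intramolecular hydroacylations of 2-(prop-1-en-2-yl)benzaldehydes to 3-substituted indan-1-ones and of 2-(2-substituted allyl)benzaldehydes to 3-substituted 3,4-dihydronaphthalen-1(2H)-ones; here an oxygen stands in the tether, so the same regiochemistry gives a chroman-4-one, which has not been shown for an aryl vinyl ether. The single new stereocentre C2 is created in the hydride transfer, and its configuration is decided by which face of the 1,1-disubstituted olefin the bisphosphine–rhodium fragment binds, the aryl and aryloxy substituents being the groups it tells apart. The step needs regioselectivity against the electronically favoured placing of rhodium on the oxygenated, benzylic C2, which would end in a 2-aryl-2-methylbenzofuran-3-one; this should be secured because that insertion gives a tertiary alkyl rhodium that reverts faster than it can eliminate to a quaternary centre, and the bulky aryl groups of the ligand add to the penalty. Chemoselectivity over the chain olefins follows from their being trisubstituted and unable to chelate, and all phenols are capped so that no phenoxide can hold rhodium away from the olefin or release acid that would hydrolyse the enol ether. No base is present, so the new centre cannot be lost through opening of ring C.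

Step 9
Reactants: 17 (2S)-2-[3-geranyl-4-(methoxymethoxy)phenyl]-5,7-bis(methoxymethoxy)-2,3-dihydro-4H-chromen-4-one
Product: 18 (2S)-2-(3-geranyl-4-hydroxyphenyl)-5,7-dihydroxy-2,3-dihydro-4H-chromen-4-one
Conditions: 3 M aq. HCl, MeOH, 45 °C
Reagents that add atoms: none
Why: Acid-catalysed acetal exchange with methanol removes all three MOM ethers as dimethoxymethane, the one at C5 next to the ketone fastest; no base is used, so C2, which epimerises through ring opening under basic conditions, should be kept, and the moderate temperature is meant to spare the geranyl chain.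

## Compound list

1 | 2,4-dibromophenol | Oc1ccc(Br)cc1Br | starting material
2 | 2,4-dibromo-1-(methoxymethoxy)benzene | COCOc1ccc(Br)cc1Br | intermediate
3 | geranyl bromide, (2E)-1-bromo-3,7-dimethylocta-2,6-diene | CC(C)=CCC/C(C)=C/CBr | starting material
4 | [5-bromo-2-(methoxymethoxy)phenyl]lithium | [Li]c1cc(Br)ccc1OCOC | intermediate
5 | [5-bromo-2-(methoxymethoxy)phenyl]copper | [Cu]c1cc(Br)ccc1OCOC | intermediate
6 | 4-bromo-2-[(2E)-3,7-dimethylocta-2,6-dien-1-yl]-1-(methoxymethoxy)benzene | CC(C)=CCC/C(C)=C/Cc1cc(Br)ccc1OCOC | intermediate
7 | N-methoxy-N-methylacetamide | CC(=O)N(C)OC | starting material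
8 | {3-[(2E)-3,7-dimethylocta-2,6-dien-1-yl]-4-(methoxymethoxy)phenyl}lithium | CC(C)=CCC/C(C)=C/Cc1cc([Li])ccc1OCOC | intermediate
9 | lithium 1-{3-[(2E)-3,7-dimethylocta-2,6-dien-1-yl]-4-(methoxymethoxy)phenyl}-1-[methoxy(methyl)amino]ethan-1-olate | CC(C)=CCC/C(C)=C/Cc1cc(C(C)(O[Li])N(C)OC)ccc1OCOC | intermediate
10 | 1-{3-[(2E)-3,7-dimethylocta-2,6-dien-1-yl]-4-(methoxymethoxy)phenyl}ethan-1-one | CC(C)=CCC/C(C)=C/Cc1cc(C(C)=O)ccc1OCOC | intermediate
11 | potassium 1-{3-[(2E)-3,7-dimethylocta-2,6-dien-1-yl]-4-(methoxymethoxy)phenyl}ethen-1-olate | CC(C)=CCC/C(C)=C/Cc1cc(C(=C)O[K])ccc1OCOC | intermediate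
12 | 1-{3-[(2E)-3,7-dimethylocta-2,6-dien-1-yl]-4-(methoxymethoxy)phenyl}ethenyl trifluoromethanesulfonate | CC(C)=CCC/C(C)=C/Cc1cc(C(=C)OS(=O)(=O)C(F)(F)F)ccc1OCOC | intermediate
13 | 2-(1-{3-[(2E)-3,7-dimethylocta-2,6-dien-1-yl]-4-(methoxymethoxy)phenyl}ethenyl)-4,4,5,5-tetramethyl-1,3,2-dioxaborolane | CC(C)=CCC/C(C)=C/Cc1cc(C(=C)B2OC(C)(C)C(C)(C)O2)ccc1OCOC | intermediate
14 | 2,4,6-trihydroxybenzaldehyde | O=Cc1c(O)cc(O)cc1O | starting material
15 | 2-hydroxy-4,6-bis(methoxymethoxy)benzaldehyde | O=Cc1c(O)cc(OCOC)cc1OCOC | intermediate
16 | 2-[(1-{3-[(2E)-3,7-dimethylocta-2,6-dien-1-yl]-4-(methoxymethoxy)phenyl}ethenyl)oxy]-4,6-bis(methoxymethoxy)benzaldehyde | CC(C)=CCC/C(C)=C/Cc1cc(C(=C)Oc2cc(OCOC)cc(OCOC)c2C=O)ccc1OCOC | intermediate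
17 | (2S)-2-{3-[(2E)-3,7-dimethylocta-2,6-dien-1-yl]-4-(methoxymethoxy)phenyl}-5,7-bis(methoxymethoxy)-2,3-dihydro-4H-chromen-4-one | CC(C)=CCC/C(C)=C/Cc1cc([C@@H]2CC(=O)c3c(OCOC)cc(OCOC)cc3O2)ccc1OCOC | intermediate
18 | (2S)-2-{3-[(2E)-3,7-dimethylocta-2,6-dien-1-yl]-4-hydroxyphenyl}-5,7-dihydroxy-2,3-dihydro-4H-chromen-4-one | CC(C)=CCC/C(C)=C/Cc1cc([C@@H]2CC(=O)c3c(O)cc(O)cc3O2)ccc1O | target

## Step count and risks

Total: 9 steps. Longest linear sequence: 8 steps (steps 1, 2, 3, 4, 5, 7, 8, 9 from 2,4-dibromophenol 1); step 6 is a one-step side branch.

**Step 8 (key step, proposed new method).** Four things may go wrong.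
- Insertion with the reverse regiochemistry, rhodium on C2, leading to five-membered ring closure.
- Decarbonylation of the hindered acyl rhodium, because the electron-rich 1,1-disubstituted enol ether binds only weakly.
- Hydrolysis of the enol ether by traces of acid from the cationic complex.
- Low facial selectivity.

Fallback by known chemistry, setting out from bromide 6 and rejoining at 17, so that steps 3 to 8 are not needed and step 6 is replaced by the protection of F2: 6 is lithiated (n-BuLi, THF, −78 °C) and quenched with B(Oi-Pr)3 to give [3-geranyl-4-(methoxymethoxy)phenyl]boronic acid F1. Commercial 5,7-dihydroxy-4H-chromen-4-one F2 is converted with NaH and MOMCl in DMF into 5,7-bis(methoxymethoxy)-4H-chromen-4-one F3. Enantioselective conjugate addition of F1 to F3 under [Rh(OH)(cod)]2 (monovalent rhodium) and an electron-poor atropisomeric bisphosphine in toluene–water at room temperature, without added base, forms C2–C1′ and gives 17 directly.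

**Step 7.** The hindered 1-arylvinyl pinacol boronate may transfer slowly to copper, the salicylaldehyde-type phenol may tie up copper as a chelate, and protodeboronation or oxidative homocoupling of the boronate may win.

Fallback setting out from 6 and 15 and rejoining at 16:
- 6 is lithiated and carboxylated with CO2 to 3-geranyl-4-(methoxymethoxy)benzoic acid F4.
- F4 is esterified with 15 (EDC·HCl, DMAP, CH2Cl2) to 2-formyl-3,5-bis(methoxymethoxy)phenyl 3-geranyl-4-(methoxymethoxy)benzoate F5.
- The aldehyde is masked (HC(OMe)3, pyridinium tosylate, MeOH) as 2-(dimethoxymethyl)-3,5-bis(methoxymethoxy)phenyl 3-geranyl-4-(methoxymethoxy)benzoate F6.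
- Carbonyl methylenation of the aryl ester with Cp2TiMe2 in toluene at 70 °C gives 2-(dimethoxymethyl)-1-({1-[3-geranyl-4-(methoxymethoxy)phenyl]ethenyl}oxy)-3,5-bis(methoxymethoxy)benzene F7.
- Brief hydrolysis of the very electron-rich benzaldehyde acetal (pyridinium tosylate, aqueous acetone, 0 °C) returns 16.

**Step 4.** The enol triflate carries an aryl group with a para oxygen and may ionise or eliminate to the arylalkyne during formation, chromatography or the following borylation.

Fallback setting out from 10 and rejoining at 13 (steps 4 and 5 replaced): 10 is condensed with 2,4,6-triisopropylbenzenesulfonohydrazide to N′-{1-[3-geranyl-4-(methoxymethoxy)phenyl]ethylidene}-2,4,6-tri(propan-2-yl)benzenesulfonohydrazide F8. A Shapiro reaction (n-BuLi, 2.2 equiv, THF–TMEDA, −78 to 0 °C) gives {1-[3-geranyl-4-(methoxymethoxy)phenyl]ethenyl}lithium F9, which is trapped with 2-isopropoxy-4,4,5,5-tetramethyl-1,3,2-dioxaborolane to give 13.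

**Step 9.** Acid may add the freed C4′ hydroxyl to the neighbouring olefin or hydrate the chain before the two less activated MOM ethers are gone, and prolonged heating may erode C2.

Fallback setting out from 17 and rejoining at 18: trimethylsilyl triflate with 2,2′-bipyridyl in CH2Cl2 at 0 °C exchanges each aryl MOM ether for a silyl ether under non-protic conditions, giving (2S)-2-[3-geranyl-4-(trimethylsilyloxy)phenyl]-5,7-bis(trimethylsilyloxy)-2,3-dihydro-4H-chromen-4-one F10. Neutral hydrolysis in aqueous THF then gives 18.

## Further compounds

F1 | step 8 | {3-[(2E)-3,7-dimethylocta-2,6-dien-1-yl]-4-(methoxymethoxy)phenyl}boronic acid | CC(C)=CCC/C(C)=C/Cc1cc(B(O)O)ccc1OCOC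
F2 | step 8 | 5,7-dihydroxy-4H-chromen-4-one (purchased) | O=c1ccoc2cc(O)cc(O)c12
F3 | step 8 | 5,7-bis(methoxymethoxy)-4H-chromen-4-one | O=c1ccoc2cc(OCOC)cc(OCOC)c12
F4 | step 7 | 3-[(2E)-3,7-dimethylocta-2,6-dien-1-yl]-4-(methoxymethoxy)benzoic acid | CC(C)=CCC/C(C)=C/Cc1cc(C(=O)O)ccc1OCOC
F5 | step 7 | 2-formyl-3,5-bis(methoxymethoxy)phenyl 3-[(2E)-3,7-dimethylocta-2,6-dien-1-yl]-4-(methoxymethoxy)benzoate | CC(C)=CCC/C(C)=C/Cc1cc(C(=O)Oc2cc(OCOC)cc(OCOC)c2C=O)ccc1OCOC
F6 | step 7 | 2-(dimethoxymethyl)-3,5-bis(methoxymethoxy)phenyl 3-[(2E)-3,7-dimethylocta-2,6-dien-1-yl]-4-(methoxymethoxy)benzoate | CC(C)=CCC/C(C)=C/Cc1cc(C(=O)Oc2cc(OCOC)cc(OCOC)c2C(OC)OC)ccc1OCOC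
F7 | step 7 | 2-(dimethoxymethyl)-1-[(1-{3-[(2E)-3,7-dimethylocta-2,6-dien-1-yl]-4-(methoxymethoxy)phenyl}ethenyl)oxy]-3,5-bis(methoxymethoxy)benzene | CC(C)=CCC/C(C)=C/Cc1cc(C(=C)Oc2cc(OCOC)cc(OCOC)c2C(OC)OC)ccc1OCOC
F8 | step 4 | N′-(1-{3-[(2E)-3,7-dimethylocta-2,6-dien-1-yl]-4-(methoxymethoxy)phenyl}ethylidene)-2,4,6-tri(propan-2-yl)benzenesulfonohydrazide | CC(C)=CCC/C(C)=C/Cc1cc(C(C)=NNS(=O)(=O)c2c(C(C)C)cc(C(C)C)cc2C(C)C)ccc1OCOC
F9 | step 4 | (1-{3-[(2E)-3,7-dimethylocta-2,6-dien-1-yl]-4-(methoxymethoxy)phenyl}ethenyl)lithium | CC(C)=CCC/C(C)=C/Cc1cc(C(=C)[Li])ccc1OCOC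
F10 | step 9 | (2S)-2-{3-[(2E)-3,7-dimethylocta-2,6-dien-1-yl]-4-(trimethylsilyloxy)phenyl}-5,7-bis(trimethylsilyloxy)-2,3-dihydro-4H-chromen-4-one | CC(C)=CCC/C(C)=C/Cc1cc([C@@H]2CC(=O)c3c(O[Si](C)(C)C)cc(O[Si](C)(C)C)cc3O2)ccc1O[Si](C)(C)C
A1 | alternative 1 | methyl 3-[(2E)-3,7-dimethylocta-2,6-dien-1-yl]-4-(triisopropylsilyloxy)benzoate | CC(C)=CCC/C(C)=C/Cc1cc(C(=O)OC)ccc1O[Si](C(C)C)(C(C)C)C(C)C
A2 | alternative 1 | methyl coumalate, methyl 2-oxo-2H-pyran-5-carboxylate | COC(=O)c1ccc(=O)oc1
A3 | alternative 1 | {[(4E)-5,9-dimethyldeca-4,8-dien-1-yn-1-yl]oxy}tri(propan-2-yl)silane | CC(C)=CCC/C(C)=C/CC#CO[Si](C(C)C)(C(C)C)C(C)C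
A4 | alternative 2 | 2-{3-[(2E)-3,7-dimethylocta-2,6-dien-1-yl]-4-(methoxymethoxy)phenyl}-1,3-dioxolane | CC(C)=CCC/C(C)=C/Cc1cc(C2OCCO2)ccc1OCOC
A5 | alternative 2 | 6-methylhept-5-en-1-yne | CC(C)=CCCC#C
A6 | alternative 2 | 2-[3-(chloromethyl)-4-(methoxymethoxy)phenyl]-1,3-dioxolane | ClCc1cc(C2OCCO2)ccc1OCOC
A7 | alternative 2 | [(1E)-2,6-dimethylhepta-1,5-dien-1-yl]dimethylalane | CC(C)=CCC/C(C)=C/[Al](C)C
A8 | alternative 3 | (3R)-3-[tert-butyl(dimethyl)silyloxy]-3-{3-[(2E)-3,7-dimethylocta-2,6-dien-1-yl]-4-(methoxymethoxy)phenyl}-1-(2,4,6-trihydroxyphenyl)propan-1-one | CC(C)=CCC/C(C)=C/Cc1cc([C@H](O[Si](C)(C)C(C)(C)C)CC(=O)c2c(O)cc(O)cc2O)ccc1OCOC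
A9 | alternative 3 | 6-[(4R)-4-[tert-butyl(dimethyl)silyloxy]-4-{3-[(2E)-3,7-dimethylocta-2,6-dien-1-yl]-4-(methoxymethoxy)phenyl}-2-oxobutyl]-4-hydroxy-2H-pyran-2-one | CC(C)=CCC/C(C)=C/Cc1cc([C@H](O[Si](C)(C)C(C)(C)C)CC(=O)Cc2cc(O)cc(=O)o2)ccc1OCOC
A10 | alternative 3 | methyl (9R)-9-[tert-butyl(dimethyl)silyloxy]-9-{3-[(2E)-3,7-dimethylocta-2,6-dien-1-yl]-4-(methoxymethoxy)phenyl}-3,5,7-trioxononanoate | CC(C)=CCC/C(C)=C/Cc1cc([C@H](O[Si](C)(C)C(C)(C)C)CC(=O)CC(=O)CC(=O)CC(=O)OC)ccc1OCOC
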